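**Retrosynthetic overview**
1. The polyene-cyclisation / sclareolide logic is avoided: ring B is bought as (R)-carvone (supplies C5, the C7=C8 alkene and C17); C10 is set by two enolate alkylations.
2. Ring A is closed second by double ozonolysis and an intramolecular aldol that installs the 2α-OH directly.
3. C4 (18-Me α, 19-CH2OH β) comes from the C4 ketone in two steps: Corey–Chaykovsky spiro-epoxide, then Me3Al opening at the tertiary carbon (bold).
4. The whole C11–C16 chain (fragment 2, Negishi carboalumination) is added to the C9 carbonyl as an organolithium; Pd(OAc)2/formate hydrogenolysis of the tertiary allylic ester (bold key step) sets 9α-H and keeps the C7=C8 alkene.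
5. End game: global desilylation, then selective C15 succinylation. Ring order: B (chiral pool), then A.

Assumption: labdane numbering is used throughout (C1–C10 decalin, C11–C16 side chain, C17 on C8, C18 α and C19 β on C4, C20 on C10; α = face opposite C20); 1, 12 and all reagents are taken as commercial.

**Route**

Step 1
Reactants: 1 (R)-(−)-carvone
Product: 3 6-methylcarvone (C6 epimer mixture), via lithium dienolate 2 (not isolated)
Conditions: LiN(i-Pr)2, THF, −78 °C; then MeI, −78 → 0 °C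
Reagents that add atoms: iodomethane, CI
Why: kinetic α′-deprotonation gives the cross-conjugated lithium dienolate, which is C-methylated (enolate alkylation, SN2); the new centre is re-enolised in step 2, so its configuration is irrelevant.

Step 2
Reactants: 3 6-methylcarvone
Product: 5 (5S,6S)-6-allyl-6-methylcarvone, via lithium enolate 4 (not isolated)
Conditions: LiN(i-Pr)2, THF, −78 → 0 °C; then allyl bromide, DMPU, −78 → −20 °C
Reagents that add atoms: allyl bromide, C=CCBr
Why: enolate alkylation in which allyl bromide approaches the tetrasubstituted enolate anti to the neighbouring isopropenyl group, so the quaternary carbon (future C10) carries allyl (future C1) trans and methyl (C20) cis to isopropenyl.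

Step 3
Reactants: 5 (5S,6S)-6-allyl-6-methylcarvone
Product: 7 keto-aldehyde 2-[(1S,6R)-6-acetyl-1,3-dimethyl-2-oxocyclohex-3-en-1-yl]acetaldehyde, via bis-ozonide 6 (not isolated)
Conditions: O3 (titrated, 2 equiv), CH2Cl2, −78 °C; then PPh3, −78 °C → rt
Reagents that add atoms: ozone, [O-][O+]=O
Why: ozonolysis with reductive work-up cleaves the two electron-rich terminal alkenes much faster than the electron-poor enone alkene, unmasking the C2 aldehyde and the C4 methyl ketone without touching C5 or C10.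

Step 4
Reactants: 7 keto-aldehyde
Product: 8 2α-hydroxy-8,10β-dimethyl-5αH-decal-7-ene-4,9-dione
Conditions: K2CO3, MeOH, 0 °C → rt
Reagents that add atoms: none
Why: reversible intramolecular aldol addition (6-enolexo) of the methyl-ketone enolate (C3) to the aldehyde (C2) closes ring A; under thermodynamic control the trans fusion is kept and the hydroxyl sits equatorial (2α), away from the syn-axial C20 methyl.

Step 5
Reactants: 8 hydroxy-dione
Product: 9 2α-(tert-butyldimethylsilyloxy) dione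
Conditions: TBSCl, imidazole, DMF, rt
Reagents that add atoms: tert-butyldimethylsilyl chloride, CC(C)(C)[Si](C)(C)Cl
Why: imidazole-promoted O-silylation of the unhindered equatorial alcohol blocks retro-aldol and β-elimination in the later basic and Lewis-acidic steps.

Step 6
Reactants: 9 silyloxy dione
Product: 10 C4 spiro-epoxide (oxirane CH2 α, O β)
Conditions: Me3SI, KN(SiMe3)2, THF, −10 °C; then 9, −10 → 0 °C
Reagents that add atoms: trimethylsulfonium iodide, C[S+](C)C.[I-]
Why: Corey–Chaykovsky epoxidation in which the sulfonium ylide attacks only the saturated C4 ketone (the C9 carbonyl is conjugated and neopentyl) along the equatorial α trajectory, because the axial β path is blocked by the syn-axial C20 methyl.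

Step 7
Reactants: 10 spiro-epoxide
Product: 11 C19 alcohol, 4β-(hydroxymethyl)-4α,8,10β-trimethyl-2α-(TBSO)-5αH-decal-7-en-9-one
Conditions: Me3Al (4 equiv), CH2Cl2, −78 → 0 °C; aq. KNaC4H4O6 work-up
Reagents that add atoms: trimethylaluminium, C[Al](C)C
Why: organoaluminium alkylative opening of a 2,2-disubstituted oxirane at its tertiary carbon (Lewis-acid-assisted, borderline SN1/SN2), with methyl delivered to C4 anti to the breaking C–O bond from the open α face, so C4 becomes quaternary with 18-CH3 α and 19-CH2OH β.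

Step 8
Reactants: 12 tert-butyl(but-3-yn-1-yloxy)dimethylsilane
Product: 15 (2E)-5-(tert-butyldimethylsilyloxy)-3-methylpent-2-en-1-ol, via alkenylalane 13 (not isolated), via lithium aluminate 14 (not isolated)
Conditions: Me3Al (2.5 equiv), Cp2ZrCl2 (0.25 equiv), CH2Cl2, 0 °C → rt; then n-BuLi, hexane, −78 °C; then (CH2O)n, THF, rt
Reagents that add atoms: trimethylaluminium, C[Al](C)C; formaldehyde (as paraformaldehyde), C=O
Why: Negishi zirconium-catalysed carboalumination adds methyl and aluminium syn across the terminal alkyne, and the derived aluminate is hydroxymethylated with retention, fixing the 13E trisubstituted alkene.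

Step 9
Reactants: 15 allylic alcohol
Product: 16 (2E)-1-(tert-butyldiphenylsilyloxy)-5-(tert-butyldimethylsilyloxy)-3-methylpent-2-ene
Conditions: TBDPSCl, imidazole, CH2Cl2, rt
Reagents that add atoms: tert-butyldiphenylsilyl chloride, CC(C)(C)[Si](Cl)(c1ccccc1)c1ccccc1
Why: O-silylation of the primary allylic alcohol with a group that survives acid, organolithium and zerovalent palladium chemistry.

Step 10
Reactants: 16 bis-silyl ether
Product: 17 (3E)-5-(tert-butyldiphenylsilyloxy)-3-methylpent-3-en-1-ol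
Conditions: PPTS, EtOH, 40 °C
Reagents that add atoms: none
Why: acid-catalysed solvolysis removes the primary alkyl tert-butyldimethylsilyl ether much faster than the bulkier, more acid-stable tert-butyldiphenylsilyl ether.

Step 11
Reactants: 17 homoallylic alcohol
Product: 18 (2E)-1-(tert-butyldiphenylsilyloxy)-5-iodo-3-methylpent-2-ene
Conditions: I2, PPh3, imidazole, CH2Cl2, 0 °C → rt
Reagents that add atoms: iodine, II
Why: Appel-type iodination (SN2 on the alkoxyphosphonium ion) of the primary alcohol.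

Step 12
Reactants: 11 C19 alcohol enone; 18 side-chain iodide (fragment 2)
Product: 22 C9 tertiary allylic bis(3-methylbutanoate), via alkyllithium 19 (not isolated), via lithium alkoxide 20 (not isolated), via dilithium dialkoxide 21 (not isolated)
Conditions: 18, t-BuLi (2.1 equiv), Et2O, −78 °C; 11, LiN(SiMe3)2 (1.0 equiv), THF, −78 °C; mix, −78 → −40 °C; then Me2CHCH2COCl (3 equiv), −78 → 0 °C
Reagents that add atoms: 3-methylbutanoyl chloride, CC(C)CC(Cl)=O
Why: lithium–iodine exchange gives the primary alkyllithium, which adds 1,2 to the enone carbonyl along the axial α trajectory anti to the C20 methyl (side chain α, oxygen β at C9), and O-acylation of both alkoxides installs the 19-ester and makes the C9 oxygen an allylic leaving group.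

Step 13
Reactants: 22 tertiary allylic bis-ester
Product: 23 (13E)-15-(TBDPSO)-2α-(TBSO)-labda-7,13-dien-19-yl 3-methylbutanoate
Conditions: Pd(OAc)2 (5 mol %), n-Bu3P (5 mol %), HCO2H, Et3N, THF, 40 °C
Reagents that add atoms: none
Why: Tsuji–Mandai hydrogenolysis in which zerovalent palladium ionises the tertiary allylic ester anti (from the α face), formate gives a palladium hydride by decarboxylation, and hydride is transferred on the palladium face to the more substituted allyl terminus C9, so net inversion gives 9α-H with the side chain β and leaves the alkene at C7=C8.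

Step 14
Reactants: 23 bis-silyl ether
Product: 24 (13E)-2α,15-dihydroxylabda-7,13-dien-19-yl 3-methylbutanoate
Conditions: Bu4NF, AcOH, THF, rt
Reagents that add atoms: none
Why: fluoride-mediated cleavage of both silyl ethers (Si–F bond formation), buffered with acetic acid so the ester and the allylic alcohol are untouched.

Step 15
Reactants: 24 diol
Product: 25 CNP0118741.1, (13E)-2α-hydroxy-19-(3-methylbutanoyloxy)labda-7,13-dien-15-yl methyl butanedioate
Conditions: MeO2CCH2CH2COCl (1.05 equiv), 2,4,6-collidine, CH2Cl2, −78 °C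
Reagents that add atoms: methyl 4-chloro-4-oxobutanoate, COC(=O)CCC(Cl)=O
Why: chemoselective acylation (nucleophilic acyl substitution) of the unhindered primary allylic 15-OH over the secondary 2α-OH with one equivalent of acid chloride and a hindered pyridine base; no stereocentre is touched.

**Compound list**

1 | (R)-(−)-carvone, (5R)-2-methyl-5-(prop-1-en-2-yl)cyclohex-2-en-1-one | CC(=C)[C@@H]1CC=C(C)C(=O)C1 | starting material
2 | lithium dienolate of 1 (C1=C6 enolate, C5 unchanged) | [Li+].[O-]C1=C[C@H](C(C)=C)CC=C1C | intermediate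
3 | 6-methylcarvone, (5R,6RS)-2,6-dimethyl-5-(prop-1-en-2-yl)cyclohex-2-en-1-one (C6 epimers) | O=C1C(C)=CC[C@@H](C(C)=C)C1C | intermediate
4 | lithium enolate of 3 (tetrasubstituted C1=C6 enolate) | [Li+].[O-]C1=C(C)[C@H](C(C)=C)CC=C1C | intermediate
5 | (5S,6S)-6-allyl-2,6-dimethyl-5-(prop-1-en-2-yl)cyclohex-2-en-1-one (allyl trans, methyl cis to isopropenyl) | C=CC[C@]1(C)C(=O)C(C)=CC[C@H]1C(C)=C | intermediate
6 | bis-ozonide of 5 (1,2,4-trioxolanes in place of both terminal alkenes; trioxolane carbons unassigned) | C1OC(C[C@]2(C)C(=O)C(C)=CC[C@H]2C2(C)OCOO2)OO1 | intermediate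
7 | 2-[(1S,6R)-6-acetyl-1,3-dimethyl-2-oxocyclohex-3-en-1-yl]acetaldehyde (CH2CHO trans to acetyl) | O=CC[C@]1(C)C(=O)C(C)=CC[C@H]1C(C)=O | intermediate
8 | 2α-hydroxy-8,10β-dimethyl-5αH-decal-7-ene-4,9-dione (trans-fused) | O=C1C(C)=CC[C@H]2C(=O)C[C@H](O)C[C@]12C | intermediate
9 | 2α-(tert-butyldimethylsilyloxy)-8,10β-dimethyl-5αH-decal-7-ene-4,9-dione | O=C1C(C)=CC[C@H]2C(=O)C[C@H](O[Si](C)(C)C(C)(C)C)C[C@]12C | intermediate
10 | C4 spiro-oxirane of 9 (oxirane CH2 α, O β; C9 enone retained) | O=C1C(C)=CC[C@H]2[C@]3(CO3)C[C@H](O[Si](C)(C)C(C)(C)C)C[C@]12C | intermediate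
11 | 4β-(hydroxymethyl)-4α,8,10β-trimethyl-2α-(tert-butyldimethylsilyloxy)-5αH-decal-7-en-9-one | O=C1C(C)=CC[C@H]2[C@@](C)(CO)C[C@H](O[Si](C)(C)C(C)(C)C)C[C@]12C | intermediate
12 | tert-butyl(but-3-yn-1-yloxy)dimethylsilane | C#CCCO[Si](C)(C)C(C)(C)C | starting material
13 | [(1E)-4-(tert-butyldimethylsilyloxy)-2-methylbut-1-en-1-yl]dimethylalane | C[Al](C)/C=C(\C)CCO[Si](C)(C)C(C)(C)C | intermediate
14 | lithium butyl[(1E)-4-(tert-butyldimethylsilyloxy)-2-methylbut-1-en-1-yl]dimethylaluminate | [Li+].CCCC[Al-](C)(C)/C=C(\C)CCO[Si](C)(C)C(C)(C)C | intermediate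
15 | (2E)-5-(tert-butyldimethylsilyloxy)-3-methylpent-2-en-1-ol | OC/C=C(\C)CCO[Si](C)(C)C(C)(C)C | intermediate
16 | (2E)-1-(tert-butyldiphenylsilyloxy)-5-(tert-butyldimethylsilyloxy)-3-methylpent-2-ene | CC(C)(C)[Si](OC/C=C(\C)CCO[Si](C)(C)C(C)(C)C)(c1ccccc1)c1ccccc1 | intermediate
17 | (3E)-5-(tert-butyldiphenylsilyloxy)-3-methylpent-3-en-1-ol | CC(C)(C)[Si](OC/C=C(\C)CCO)(c1ccccc1)c1ccccc1 | intermediate
18 | (2E)-1-(tert-butyldiphenylsilyloxy)-5-iodo-3-methylpent-2-ene | CC(C)(C)[Si](OC/C=C(\C)CCI)(c1ccccc1)c1ccccc1 | intermediate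
19 | [(3E)-5-(tert-butyldiphenylsilyloxy)-3-methylpent-3-en-1-yl]lithium | CC(C)(C)[Si](OC/C=C(\C)CC[Li])(c1ccccc1)c1ccccc1 | intermediate
20 | lithium 19-alkoxide of 11 | [Li+].O=C1C(C)=CC[C@H]2[C@@](C)(C[O-])C[C@H](O[Si](C)(C)C(C)(C)C)C[C@]12C | intermediate
21 | dilithium 9β,19-dialkoxide (side chain 9α, Δ7) | [Li+].[Li+].CC(C)(C)[Si](OC/C=C(\C)CC[C@]1([O-])C(C)=CC[C@H]2[C@@](C)(C[O-])C[C@H](O[Si](C)(C)C(C)(C)C)C[C@]12C)(c1ccccc1)c1ccccc1 | intermediate
22 | 9β,19-bis(3-methylbutanoyloxy) compound: side chain 9α, 2α-OTBS, 15-OTBDPS, Δ7, 13E | CC(C)(C)[Si](OC/C=C(\C)CC[C@]1(OC(=O)CC(C)C)C(C)=CC[C@H]2[C@@](C)(COC(=O)CC(C)C)C[C@H](O[Si](C)(C)C(C)(C)C)C[C@]12C)(c1ccccc1)c1ccccc1 | intermediate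
23 | (13E)-15-(tert-butyldiphenylsilyloxy)-2α-(tert-butyldimethylsilyloxy)labda-7,13-dien-19-yl 3-methylbutanoate | CC(C)(C)[Si](OC/C=C(\C)CC[C@H]1C(C)=CC[C@H]2[C@@](C)(COC(=O)CC(C)C)C[C@H](O[Si](C)(C)C(C)(C)C)C[C@]12C)(c1ccccc1)c1ccccc1 | intermediate
24 | (13E)-2α,15-dihydroxylabda-7,13-dien-19-yl 3-methylbutanoate | OC/C=C(\C)CC[C@H]1C(C)=CC[C@H]2[C@@](C)(COC(=O)CC(C)C)C[C@H](O)C[C@]12C | intermediate
25 | CNP0118741.1, (13E)-2α-hydroxy-19-(3-methylbutanoyloxy)labda-7,13-dien-15-yl methyl butanedioate | COC(=O)CCC(=O)OC/C=C(\C)CC[C@H]1C(C)=CC[C@H]2[C@@](C)(COC(=O)CC(C)C)C[C@H](O)C[C@]12C | target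

**Totals and risks**

Total step count: 15. Longest linear sequence: 11 steps (steps 1–7 and 12–15); fragment 2 takes steps 8–11.

Step 7 (Me3Al opening of the spiro-epoxide) is the most likely to fail, because a Meinwald hydride shift or elimination to an allylic alcohol can outrun methyl transfer at this congested tertiary centre. The fallback sets out from 10 and comes back at 11, and introduces the methyl as an electrophile instead. Run the Meinwald rearrangement on purpose (BF3·OEt2, CH2Cl2, −78 °C) to give the C4–H 4-carbaldehyde F1. Methylate its potassium enolate from the α face (KOt-Bu, MeI, THF, 0 °C) to give the 4α-methyl-4β-carbaldehyde F2. Reduce the aldehyde with NaBH4 (MeOH, −78 °C) to 11.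

Step 12 (addition of 19 to the neopentyl enone carbonyl and double acylation) can fail by γ-deprotonation of the enone by the basic alkyllithium or by sluggish acylation of the tertiary alkoxide. The fallback sets out from 11 and comes back at 22, using a slim, much less basic sp nucleophile. Silylate commercial (2E)-3-methylpent-2-en-4-yn-1-ol (TBDPSCl, imidazole) to the enyne silyl ether F3 and deprotonate with n-BuLi to the lithium acetylide F4. Add F4 to lithium alkoxide 20 to give the propargylic dialkoxide F5, and trap with 3-methylbutanoyl chloride to give the 11,12-didehydro bis-ester F6. Saturate only the triple bond with diimide (2-nitrobenzenesulfonohydrazide, Et3N, CH2Cl2, rt; trisubstituted alkenes react far more slowly) to reach 22.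

Step 13 (Pd(OAc)2/formate hydrogenolysis) can fail by hydride delivery to C7 (giving the C8=C9 alkene) or by β-hydride elimination to dienes. The fallback sets out from 11 and comes back at 23, replacing the palladium hydride by a sigmatropic hydrogen transfer. Add 19 to 20 as in step 12 but quench 21 with aqueous NH4Cl to give the 9β,19-diol F7. Acylate only the primary hydroxyl (3-methylbutanoyl chloride, pyridine, 0 °C) to the mono-ester F8. Dauben oxidative transposition with C5H5NH[CrO3Cl] gives the 8-en-7-one F9, and Luche reduction (NaBH4, CeCl3·7H2O, MeOH, −78 °C) gives the 7β-allylic alcohol F10. Myers reductive transposition follows: Mitsunobu reaction with 2-nitrobenzenesulfonohydrazide (PPh3, DEAD, −30 °C) gives, with inversion, the 7α-sulfonylhydrazine F11. On warming F11 loses sulfinic acid to the 7α-allylic diazene F12, whose retro-ene loss of N2 puts hydrogen on C9 from the α face and moves the alkene to C7=C8, giving 23.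

**Further compounds**

F1 | step 7 | 2α-(tert-butyldimethylsilyloxy)-8,10β-dimethyl-9-oxo-5αH-decal-7-ene-4-carbaldehyde (C4 epimers) | O=C1C(C)=CC[C@H]2C(C=O)C[C@H](O[Si](C)(C)C(C)(C)C)C[C@]12C
F2 | step 7 | 2α-(tert-butyldimethylsilyloxy)-4α,8,10β-trimethyl-9-oxo-5αH-decal-7-ene-4β-carbaldehyde | O=C1C(C)=CC[C@H]2[C@@](C)(C=O)C[C@H](O[Si](C)(C)C(C)(C)C)C[C@]12C
F3 | step 12 | tert-butyl{[(2E)-3-methylpent-2-en-4-yn-1-yl]oxy}diphenylsilane | CC(C)(C)[Si](OC/C=C(\C)C#C)(c1ccccc1)c1ccccc1
F4 | step 12 | lithium acetylide of F3 | CC(C)(C)[Si](OC/C=C(\C)C#C[Li])(c1ccccc1)c1ccccc1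
F5 | step 12 | dilithium 9β,19-dialkoxide of the C9 alkynyl adduct (alkynyl group 9α) | [Li+].[Li+].CC(C)(C)[Si](OC/C=C(\C)C#C[C@]1([O-])C(C)=CC[C@H]2[C@@](C)(C[O-])C[C@H](O[Si](C)(C)C(C)(C)C)C[C@]12C)(c1ccccc1)c1ccccc1
F6 | step 12 | 11,12-didehydro analogue of 22 (C11≡C12) | CC(C)(C)[Si](OC/C=C(\C)C#C[C@]1(OC(=O)CC(C)C)C(C)=CC[C@H]2[C@@](C)(COC(=O)CC(C)C)C[C@H](O[Si](C)(C)C(C)(C)C)C[C@]12C)(c1ccccc1)c1ccccc1
F7 | step 13 | 9β,19-diol with the side chain 9α (2α-OTBS, 15-OTBDPS, Δ7, 13E) | CC(C)(C)[Si](OC/C=C(\C)CC[C@]1(O)C(C)=CC[C@H]2[C@@](C)(CO)C[C@H](O[Si](C)(C)C(C)(C)C)C[C@]12C)(c1ccccc1)c1ccccc1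
F8 | step 13 | 19-(3-methylbutanoate) of F7 (free tertiary 9β-OH) | CC(C)(C)[Si](OC/C=C(\C)CC[C@]1(O)C(C)=CC[C@H]2[C@@](C)(COC(=O)CC(C)C)C[C@H](O[Si](C)(C)C(C)(C)C)C[C@]12C)(c1ccccc1)c1ccccc1
F9 | step 13 | 8-en-7-one: (13E)-7-oxo-15-(TBDPSO)-2α-(TBSO)labda-8,13-dien-19-yl 3-methylbutanoate | CC(C)(C)[Si](OC/C=C(\C)CCC1=C(C)C(=O)C[C@H]2[C@@](C)(COC(=O)CC(C)C)C[C@H](O[Si](C)(C)C(C)(C)C)C[C@]12C)(c1ccccc1)c1ccccc1
F10 | step 13 | 7β-hydroxy-8-ene analogue of F9 | CC(C)(C)[Si](OC/C=C(\C)CCC1=C(C)[C@@H](O)C[C@H]2[C@@](C)(COC(=O)CC(C)C)C[C@H](O[Si](C)(C)C(C)(C)C)C[C@]12C)(c1ccccc1)c1ccccc1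
F11 | step 13 | 7α-[1-(2-nitrobenzenesulfonyl)hydrazin-1-yl]-8-ene | CC(C)(C)[Si](OC/C=C(\C)CCC1=C(C)[C@H](N(N)S(=O)(=O)c3ccccc3[N+](=O)[O-])C[C@H]2[C@@](C)(COC(=O)CC(C)C)C[C@H](O[Si](C)(C)C(C)(C)C)C[C@]12C)(c1ccccc1)c1ccccc1
F12 | step 13 | 7α-diazenyl-8-ene (allylic diazene) | CC(C)(C)[Si](OC/C=C(\C)CCC1=C(C)[C@H](N=N)C[C@H]2[C@@](C)(COC(=O)CC(C)C)C[C@H](O[Si](C)(C)C(C)(C)C)C[C@]12C)(c1ccccc1)c1ccccc1
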